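**Retrosynthetic overview**

- The target is 8α-acetoxy-14,15,16-trinorlabdane-13,18-dioic acid. The 8-OAc/13-CO2H pair is traced to a trans-fused δ-lactone (C8–O–C13, a temporary ring), the 18-CO2H to a CH2OBn group, and the C3 methylene to a 3β-OH (a temporary activating oxygen).
- Key disconnection: the C4–C5 bond (ring A) is formed together with C9–C10 (ring B) and C8–O (lactone) in one Lewis-acid epoxy-polyene tricyclisation of the open-chain epoxy diene ester 7. Ring order: A, then B, then lactone.
- Enabling feature: in 7 the tertiary epoxide carbon (future C4, carrying CH3 and the E-disposed CH2OBn) is joined by the tether C3–C2–C1–C10 to the CH terminus C5 of the C5=C10 alkene. C10 is tethered in the same way to C9 of the C8=C9 alkene, and C8 to the ester carbonyl oxygen, so each new bond closes a six-membered ring.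
- Compound 7 comes from (2E,6E)-farnesyl bromide and tert-butyl acetate by enolate alkylation, terminal allylic oxidation, Sharpless asymmetric epoxidation (source of absolute configuration) and benzylation.

Key step: step 5

Remark on the chemistry: labdane numbering is used for the bicyclic core and for the corresponding carbons of the open-chain precursors. C4 is the quaternary carbon bearing CH3 and C18, C5 the ring-fusion CH, C10 the angular carbon bearing CH3, C8 the oxygen-bearing carbon, and C9 the carbon bearing the C11–C12–C13 chain. All bicyclic compounds have 5α-H, 9α-H, 10β-CH3, 4β-CH3 (axial), the C18 group 4α (equatorial), 8β-CH3 and 8α-O. (2E,6E)-Farnesyl bromide is taken as commercially available.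

**Route**

Step 1
Reactants: 1 (2E,6E)-farnesyl bromide; 2 tert-butyl acetate
Product: 4 tert-butyl (4E,8E)-5,9,13-trimethyltetradeca-4,8,12-trienoate, via lithium enolate of tert-butyl acetate 3 (not isolated)
Conditions: LDA, THF, −78 °C; then 1, DMPU, −78 → 0 °C
Reagents that add atoms: none
Why: SN2 alkylation of a lithium ester enolate by a primary allylic bromide at the α-carbon leaves both E-alkenes untouched, and the tert-butyl ester suppresses Claisen self-condensation.

Step 2
Reactants: 4 tert-butyl (4E,8E)-5,9,13-trimethyltetradeca-4,8,12-trienoate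
Product: 5 tert-butyl (4E,8E,12E)-14-hydroxy-5,9,13-trimethyltetradeca-4,8,12-trienoate
Conditions: SeO2 (cat.), t-BuOOH, salicylic acid (cat.), CH2Cl2, 0 °C → rt
Reagents that add atoms: tert-butyl hydroperoxide, CC(C)(C)OO (oxygen delivered through catalytic SeO2)
Why: Riley allylic oxidation (ene reaction, then [2,3]-sigmatropic shift) should hydroxylate the E-methyl group of the terminal isopropylidene unit, the usual site in polyprenyl chains, and give the 12E allylic alcohol.

Step 3
Reactants: 5 tert-butyl (4E,8E,12E)-14-hydroxy-5,9,13-trimethyltetradeca-4,8,12-trienoate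
Product: 6 tert-butyl (4E,8E)-11-[(2S,3S)-3-(hydroxymethyl)-3-methyloxiran-2-yl]-5,9-dimethylundeca-4,8-dienoate
Conditions: Ti(OiPr)4 (cat.), L-(+)-diethyl tartrate (cat.), t-BuOOH, 4 Å MS, CH2Cl2, −20 °C
Reagents that add atoms: tert-butyl hydroperoxide, CC(C)(C)OO
Why: Sharpless asymmetric epoxidation touches only the allylic-alcohol alkene, and L-(+)-tartrate should deliver oxygen to the face that gives the (2S,3S)-epoxy alcohol, so both epoxide stereocenters (C3 and C4) are set by the catalyst.

Step 4
Reactants: 6 tert-butyl (4E,8E)-11-[(2S,3S)-3-(hydroxymethyl)-3-methyloxiran-2-yl]-5,9-dimethylundeca-4,8-dienoate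
Product: 7 tert-butyl (4E,8E)-11-[(2S,3S)-3-(benzyloxymethyl)-3-methyloxiran-2-yl]-5,9-dimethylundeca-4,8-dienoate
Conditions: NaH, BnBr, Bu4NI (cat.), THF, 0 °C → rt
Reagents that add atoms: benzyl bromide, BrCc1ccccc1
Why: Williamson etherification of the primary alkoxide is clean because the fully substituted epoxide carbon next to it blocks Payne rearrangement, and the tert-butyl ester is not enolised under these conditions.

Step 5
Reactants: 7 tert-butyl (4E,8E)-11-[(2S,3S)-3-(benzyloxymethyl)-3-methyloxiran-2-yl]-5,9-dimethylundeca-4,8-dienoate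
Product: 8 18-(benzyloxy)-3β-hydroxy-14,15,16-trinorlabdan-13,8α-olide
Conditions: MeAlCl2 (1.5 equiv), CH2Cl2, −78 °C; aq. NaHCO3
Reagents that add atoms: none
Why: MeAlCl2, held between the epoxide and benzyl ether oxygens, activates the epoxide, and the C5=C10 alkene opens it at the tertiary carbon C4 with inversion while the C8=C9 alkene and then the carbonyl oxygen of the tert-butyl ester add in turn; the resulting dialkoxycarbenium ion loses isobutene to leave the lactone. The closest known reaction type is the Lewis-acid-promoted epoxide-initiated cation–olefin polycyclisation (epoxy-polyene cyclisation) with carboxyl termination, the epoxide counterpart of the acid cyclisation of farnesylacetic acid to ambreinolide. Ring A closes by C4–C5 bond formation in 6-endo mode (endo opening of the epoxide at its more substituted carbon, 6-endo-trig at the alkene), ring B closes by C9–C10 bond formation in 6-endo-trig mode, and the δ-lactone closes by attack of the carbonyl oxygen on the tertiary C8 cation. C3 is carried over unchanged from the epoxide; C4 is set by the stereospecific backside opening, which turns the E-disposed CH2OBn group into the equatorial 4α substituent and the methyl group into the axial 4β one; C5, C10, C9 and C8 follow from anti addition across the two E-alkenes in an all-chair fold, which gives the trans ring fusion, H-9α and the equatorial 8α-oxygen, and the absolute sense of the fold is fixed by the (3S)-epoxide, whose C–O bond takes the equatorial position. The step needs opening at C4 and not at C3 (secured by the tertiary centre and by the alkene terminus C5 held on the C3–C2–C1–C10 tether), chair folding (secured by the E-trisubstituted alkenes) and oxygen capture at C8 instead of proton loss (secured by the six-membered reach of the ester carbonyl).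

Step 6
Reactants: 8 18-(benzyloxy)-3β-hydroxy-14,15,16-trinorlabdan-13,8α-olide
Product: 9 18-(benzyloxy)-3β-[(imidazol-1-ylcarbonothioyl)oxy]-14,15,16-trinorlabdan-13,8α-olide
Conditions: 1,1'-thiocarbonyldiimidazole, DMAP (cat.), ClCH2CH2Cl, reflux
Reagents that add atoms: 1,1'-thiocarbonyldiimidazole, S=C(n1ccnc1)n1ccnc1
Why: Thioacylation of the equatorial secondary alcohol under neutral conditions gives the Barton–McCombie precursor without touching the lactone or the benzyl ether.

Step 7
Reactants: 9 18-(benzyloxy)-3β-[(imidazol-1-ylcarbonothioyl)oxy]-14,15,16-trinorlabdan-13,8α-olide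
Product: 10 18-(benzyloxy)-14,15,16-trinorlabdan-13,8α-olide
Conditions: Bu3SnH, AIBN (cat.), toluene, reflux
Reagents that add atoms: none
Why: Barton–McCombie radical deoxygenation (stannyl radical addition to C=S, β-scission to the secondary C3 radical, hydrogen transfer from Bu3SnH) removes the temporary C3 oxygen and touches no remaining stereocenter.

Step 8
Reactants: 10 18-(benzyloxy)-14,15,16-trinorlabdan-13,8α-olide
Product: 12 benzyl 18-(benzyloxy)-8α-hydroxy-14,15,16-trinorlabdan-13-oate, via potassium 18-(benzyloxy)-8α-hydroxy-14,15,16-trinorlabdan-13-oate 11 (not isolated)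
Conditions: KOH (1.1 equiv), MeOH–H2O, 60 °C; evaporate; then BnBr, DMF, rt
Reagents that add atoms: potassium hydroxide, [K+].[OH-]; benzyl bromide, BrCc1ccccc1
Why: Saponification by acyl–oxygen cleavage opens the lactone with retention at C8, and SN2 O-alkylation of the carboxylate traps the open form as the benzyl ester before it can relactonise, the tertiary alcohol being too hindered to be alkylated.

Step 9
Reactants: 12 benzyl 18-(benzyloxy)-8α-hydroxy-14,15,16-trinorlabdan-13-oate
Product: 13 benzyl 8α-acetoxy-18-(benzyloxy)-14,15,16-trinorlabdan-13-oate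
Conditions: AcCl, N,N-dimethylaniline, CH2Cl2, 0 °C → rt
Reagents that add atoms: acetyl chloride, CC(=O)Cl
Why: O-Acylation of a hindered tertiary alcohol with an acid chloride and a weak aniline base, as established for tertiary terpenoid alcohols, proceeds without C–O cleavage, so C8 keeps its configuration.

Step 10
Reactants: 13 benzyl 8α-acetoxy-18-(benzyloxy)-14,15,16-trinorlabdan-13-oate
Product: 14 8α-acetoxy-18-hydroxy-14,15,16-trinorlabdan-13-oic acid
Conditions: H2 (1 atm), 10% Pd/C, EtOAc, rt
Reagents that add atoms: none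
Why: Catalytic hydrogenolysis cleaves both benzylic C–O bonds (ester and ether) and leaves the tertiary acetate untouched.

Step 11
Reactants: 14 8α-acetoxy-18-hydroxy-14,15,16-trinorlabdan-13-oic acid
Product: 15 8α-acetoxy-14,15,16-trinorlabdane-13,18-dioic acid
Conditions: 1-Me-AZADO (cat.), NaOCl (cat.), NaClO2, MeCN–phosphate buffer (pH 6.8), rt
Reagents that add atoms: sodium chlorite, [Na+].[O-]Cl=O
Why: Nitroxyl-catalysed alcohol oxidation coupled to a chlorite (Pinnick-type) aldehyde oxidation takes the neopentyl primary alcohol to the carboxylic acid at near-neutral pH, where the tertiary acetate survives and the quaternary C4 cannot epimerise.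

**Compound list**

1 | (2E,6E)-farnesyl bromide | CC(C)=CCC/C(C)=C/CC/C(C)=C/CBr | starting material
2 | tert-butyl acetate | CC(=O)OC(C)(C)C | starting material
3 | lithium enolate of tert-butyl acetate | [Li]OC(=C)OC(C)(C)C | intermediate
4 | tert-butyl (4E,8E)-5,9,13-trimethyltetradeca-4,8,12-trienoate | CC(C)=CCC/C(C)=C/CC/C(C)=C/CCC(=O)OC(C)(C)C | intermediate
5 | tert-butyl (4E,8E,12E)-14-hydroxy-5,9,13-trimethyltetradeca-4,8,12-trienoate | OC/C(C)=C/CC/C(C)=C/CC/C(C)=C/CCC(=O)OC(C)(C)C | intermediate
6 | tert-butyl (4E,8E)-11-[(2S,3S)-3-(hydroxymethyl)-3-methyloxiran-2-yl]-5,9-dimethylundeca-4,8-dienoate | CC(C)(C)OC(=O)CC/C=C(C)/CC/C=C(C)/CC[C@@H]1O[C@@]1(C)CO | intermediate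
7 | tert-butyl (4E,8E)-11-[(2S,3S)-3-(benzyloxymethyl)-3-methyloxiran-2-yl]-5,9-dimethylundeca-4,8-dienoate | CC(C)(C)OC(=O)CC/C=C(C)/CC/C=C(C)/CC[C@@H]1O[C@@]1(C)COCc1ccccc1 | intermediate
8 | 18-(benzyloxy)-3β-hydroxy-14,15,16-trinorlabdan-13,8α-olide | O3[C@]1(C)CC[C@@H]2[C@](C)(CC[C@H](O)[C@@]2(C)COCc4ccccc4)[C@H]1CCC3=O | intermediate
9 | 18-(benzyloxy)-3β-[(imidazol-1-ylcarbonothioyl)oxy]-14,15,16-trinorlabdan-13,8α-olide | O3[C@]1(C)CC[C@@H]2[C@](C)(CC[C@H](OC(=S)n5ccnc5)[C@@]2(C)COCc4ccccc4)[C@H]1CCC3=O | intermediate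
10 | 18-(benzyloxy)-14,15,16-trinorlabdan-13,8α-olide | O3[C@]1(C)CC[C@@H]2[C@](C)(CCC[C@@]2(C)COCc4ccccc4)[C@H]1CCC3=O | intermediate
11 | potassium 18-(benzyloxy)-8α-hydroxy-14,15,16-trinorlabdan-13-oate | O[C@]1(C)CC[C@@H]2[C@](C)(CCC[C@@]2(C)COCc3ccccc3)[C@H]1CCC(=O)[O-].[K+] | intermediate
12 | benzyl 18-(benzyloxy)-8α-hydroxy-14,15,16-trinorlabdan-13-oate | O[C@]1(C)CC[C@@H]2[C@](C)(CCC[C@@]2(C)COCc3ccccc3)[C@H]1CCC(=O)OCc4ccccc4 | intermediate
13 | benzyl 8α-acetoxy-18-(benzyloxy)-14,15,16-trinorlabdan-13-oate | CC(=O)O[C@]1(C)CC[C@@H]2[C@](C)(CCC[C@@]2(C)COCc3ccccc3)[C@H]1CCC(=O)OCc4ccccc4 | intermediate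
14 | 8α-acetoxy-18-hydroxy-14,15,16-trinorlabdan-13-oic acid | CC(=O)O[C@]1(C)CC[C@@H]2[C@](C)(CCC[C@@]2(C)CO)[C@H]1CCC(=O)O | intermediate
15 | 8α-acetoxy-14,15,16-trinorlabdane-13,18-dioic acid | CC(=O)O[C@]1(C)CC[C@@H]2[C@](C)(CCC[C@@]2(C)C(=O)O)[C@H]1CCC(=O)O | target

**Step count and risks**

Total step count: 11. Longest linear sequence: 11 steps (from 1 and 2).

Steps most likely to fail:

1. Step 5. The cascade may be interrupted by proton loss after the first or second ring closure. The activated epoxide may instead undergo a 1,2-hydride shift to the C3 ketone. Stepwise capture at C8 may erode the trans lactone fusion. Fallback: from 7, reductive epoxide opening with titanocene(III) chloride (Cp2TiCl2 cat., Mn, 2,4,6-collidine hydrochloride, THF) should give the tertiary C4 radical. This radical closes rings A and B through the same C4–C5 and C9–C10 bonds in a radical epoxy-polyene cyclisation and ends by β-hydride loss to tert-butyl 18-(benzyloxy)-3β-hydroxy-14,15,16-trinorlabd-8(17)-en-13-oate F1. Markovnikov protonation of the exocyclic alkene of F1 (p-TsOH, CH2Cl2) then gives the C8 cation, which the ester carbonyl captures with loss of isobutene, and the route is rejoined at 8.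

2. Step 9. Acyl transfer may outrun acetylation: the tertiary hydroxyl attacks the benzyl ester and re-forms the lactone, or the tertiary alcohol dehydrates under the acidic by-product. Fallback: from 10, LiAlH4 reduction of the lactone gives 18-(benzyloxy)-14,15,16-trinorlabdane-8α,13-diol F2, in which no acyl acceptor is left. Exhaustive acetylation (AcCl, N,N-dimethylaniline, warming) gives 8α,13-diacetoxy-18-(benzyloxy)-14,15,16-trinorlabdane F3. K2CO3 in MeOH at 0 °C should remove only the primary acetate and give 8α-acetoxy-18-(benzyloxy)-14,15,16-trinorlabdan-13-ol F4. Hydrogenolysis (H2, Pd/C) gives 8α-acetoxy-14,15,16-trinorlabdane-13,18-diol F5, and nitroxyl/chlorite oxidation of both primary alcohols at once comes back to the route at 15.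

3. Step 2. The ene reaction may discriminate poorly between the three trisubstituted alkenes, over-oxidise to the enal, or stall at low conversion. Fallback: from 4, the terminal alkene is functionalised through a bromohydrin instead. NBS in THF–H2O should give tert-butyl (4E,8E)-12-bromo-13-hydroxy-5,9,13-trimethyltetradeca-4,8-dienoate F6. K2CO3 in MeOH closes it to racemic tert-butyl (4E,8E)-11-(3,3-dimethyloxiran-2-yl)-5,9-dimethylundeca-4,8-dienoate F7. Periodic acid cleaves the epoxide to tert-butyl (4E,8E)-5,9-dimethyl-12-oxododeca-4,8-dienoate F8. An E-selective Wittig reaction with 2-(triphenylphosphoranylidene)propanal gives tert-butyl (4E,8E,12E)-5,9,13-trimethyl-14-oxotetradeca-4,8,12-trienoate F9, and Luche reduction (NaBH4, CeCl3, MeOH) comes back to the route at 5.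

**Further compounds**

F1 | step 5 | tert-butyl 18-(benzyloxy)-3β-hydroxy-14,15,16-trinorlabd-8(17)-en-13-oate | C=C1CC[C@@H]2[C@](C)(CC[C@H](O)[C@@]2(C)COCc3ccccc3)[C@H]1CCC(=O)OC(C)(C)C
F2 | step 9 | 18-(benzyloxy)-14,15,16-trinorlabdane-8α,13-diol | O[C@]1(C)CC[C@@H]2[C@](C)(CCC[C@@]2(C)COCc3ccccc3)[C@H]1CCCO
F3 | step 9 | 8α,13-diacetoxy-18-(benzyloxy)-14,15,16-trinorlabdane | CC(=O)O[C@]1(C)CC[C@@H]2[C@](C)(CCC[C@@]2(C)COCc3ccccc3)[C@H]1CCCOC(C)=O
F4 | step 9 | 8α-acetoxy-18-(benzyloxy)-14,15,16-trinorlabdan-13-ol | CC(=O)O[C@]1(C)CC[C@@H]2[C@](C)(CCC[C@@]2(C)COCc3ccccc3)[C@H]1CCCO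
F5 | step 9 | 8α-acetoxy-14,15,16-trinorlabdane-13,18-diol | CC(=O)O[C@]1(C)CC[C@@H]2[C@](C)(CCC[C@@]2(C)CO)[C@H]1CCCO
F6 | step 2 | tert-butyl (4E,8E)-12-bromo-13-hydroxy-5,9,13-trimethyltetradeca-4,8-dienoate (racemic) | CC(C)(O)C(Br)CC/C(C)=C/CC/C(C)=C/CCC(=O)OC(C)(C)C
F7 | step 2 | tert-butyl (4E,8E)-11-(3,3-dimethyloxiran-2-yl)-5,9-dimethylundeca-4,8-dienoate (racemic) | CC1(C)OC1CC/C(C)=C/CC/C(C)=C/CCC(=O)OC(C)(C)C
F8 | step 2 | tert-butyl (4E,8E)-5,9-dimethyl-12-oxododeca-4,8-dienoate | O=CCC/C(C)=C/CC/C(C)=C/CCC(=O)OC(C)(C)C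
F9 | step 2 | tert-butyl (4E,8E,12E)-5,9,13-trimethyl-14-oxotetradeca-4,8,12-trienoate | O=C/C(C)=C/CC/C(C)=C/CC/C(C)=C/CCC(=O)OC(C)(C)C
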